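Labels: ring A = phenanthrene ring C5–C8 (OMe on C7, ring B on C6); ring D = phenanthrene ring C1–C4 (Cl on C2, OH on C3, ring C on C4); ring B = chlorophenol ring (b1 on C6, b2 OH, b5 Cl, b6 CH2); ring C = the other phenol ring.
Retrosynthetic cuts, in order: the three O–isopropyl bonds; the phenanthrene C4a–C4b bond (back to a 16-membered cis-stilbene); the C9=C10 bond (dialdehyde); the CH2–CH2 bridge between b6 and ring C; the ring C–ring D biaryl bond; the C6–b1 biaryl bond.
Enabling feature: at the C6–b1 axis the C7 oxygen of ring A and the b6 carbon of ring B are both ortho to the axis, so they can be tied as an aryl benzoate C7–O–C(=O)–b6 whose carbonyl carbon is the later bridge CH2; chlorine on b5 leaves b1–H as the only ortho C–H of that benzoate.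
Forward: the ester is cyclised by palladium to a six-membered lactone (C6–b1 formed), then opened, O-methylated and converted into a phosphonium salt; a ring C–ring D biaryl aldehyde is made in parallel; Wittig reaction and diimide reduction give the open four-ring chain; McMurry coupling closes the 16-membered stilbene ring; photocyclisation forms the central phenanthrene ring; BCl3 frees the three phenols.
Stereochemistry: the target has no stereogenic centre; alkene geometry and the transient trans-dihydrophenanthrene are erased along the way.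

Key step: step 5

Assumption: the target is drawn without stereodescriptors, so the biaryl axes and the twist of the bay region are not controlled and the product is taken in racemic/unspecified form.

Step 1
Reactants: 1 4-bromo-3-hydroxybenzaldehyde
Product: 2 2-bromo-5-(1,3-dioxolan-2-yl)phenol
Conditions: ethylene glycol, p-TsOH (cat.), toluene, reflux, Dean–Stark
Reagents that add atoms: ethylene glycol, OCCO
Why: Acid-catalysed acetalisation driven by azeotropic water removal masks the aldehyde against the hydride of step 6 and the ylide of step 15, and the free phenol is untouched under these conditions.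

Step 2
Reactants: 3 2-chloro-5-hydroxybenzoic acid
Product: 4 propan-2-yl 2-chloro-5-(propan-2-yloxy)benzoate
Conditions: 2-bromopropane (excess), K2CO3, DMF, 70 °C
Reagents that add atoms: 2-bromopropane, CC(C)Br
Why: Twofold SN2 O-alkylation (Williamson etherification of the phenoxide plus carboxylate alkylation) installs the isopropyl ether that survives to the last step, the concomitant ester being removed in step 3.

Step 3
Reactants: 4 propan-2-yl 2-chloro-5-(propan-2-yloxy)benzoate
Product: 5 2-chloro-5-(propan-2-yloxy)benzoic acid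
Conditions: NaOH, MeOH/H2O, 65 °C; then aqueous HCl
Reagents that add atoms: sodium hydroxide, [Na+].[OH-]
Why: Saponification (acyl substitution by hydroxide) cleaves only the isopropyl ester because aryl alkyl ethers and the aryl chloride are inert to aqueous base at this temperature.

Step 4
Reactants: 5 2-chloro-5-(propan-2-yloxy)benzoic acid; 2 2-bromo-5-(1,3-dioxolan-2-yl)phenol
Product: 6 2-bromo-5-(1,3-dioxolan-2-yl)phenyl 2-chloro-5-(propan-2-yloxy)benzoate
Conditions: DCC, DMAP (cat.), CH2Cl2, 0 °C to rt
Reagents that add atoms: none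
Why: Steglich esterification, in which DCC activates the acid and DMAP relays the acyl group to the weakly nucleophilic ortho-bromophenol, forms the aryl ester tether under neutral conditions that leave the acetal intact.

Step 5
Reactants: 6 2-bromo-5-(1,3-dioxolan-2-yl)phenyl 2-chloro-5-(propan-2-yloxy)benzoate
Product: 7 7-chloro-3-(1,3-dioxolan-2-yl)-10-(propan-2-yloxy)-6H-benzo[c]chromen-6-one
Conditions: Pd(OAc)2 (cat.), PPh3, K2CO3, pivalic acid (cat.), DMA, 120 °C, argon
Reagents that add atoms: none
Why: Zerovalent palladium, formed in situ from Pd(OAc)2 and PPh3, inserts into the C–Br bond of ring A; the pivalate ligand then removes the b1 hydrogen of the benzoate in a concerted metalation–deprotonation, helped by the acidifying carbonyl and isopropoxy neighbours, to give a seven-membered diaryl palladacycle. Reductive elimination forms the C6–b1 bond and thereby closes the six-membered lactone ring, so the ring arises by biaryl C–C bond formation across the pre-formed ester tether. The closest known reaction type is the palladium-catalysed intramolecular direct arylation of aryl benzoates to 6H-benzo[c]chromen-6-ones, used for hindered biaryls, together with the analogous cyclisation of N-(2-halophenyl)benzamides in which the halide also sits on the heteroatom-bearing ring. No stereocentre is formed and the lactone-bridged axis is not configurationally fixed. Regioselectivity is built into the substrate, since bromine defines C6 and chlorine on b5 leaves b1–H as the only ortho C–H of the benzoyl ring; chemoselectivity for C–Br over the activated C–Cl bond is secured by a triarylphosphine in place of an electron-rich trialkylphosphine, and the carbonate/pivalate buffer keeps the acetal intact.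

Step 6
Reactants: 7 7-chloro-3-(1,3-dioxolan-2-yl)-10-(propan-2-yloxy)-6H-benzo[c]chromen-6-one
Product: 8 3'-chloro-4-(1,3-dioxolan-2-yl)-2'-(hydroxymethyl)-6'-(propan-2-yloxy)-[1,1'-biphenyl]-2-ol
Conditions: LiAlH4, THF, 0 °C; aqueous potassium sodium tartrate work-up
Reagents that add atoms: none
Why: Hydride reduction of the aryl ester (reductive lactone opening) releases the C7 phenol and converts the carbonyl carbon into the benzylic CH2OH on b6, while acetal and aryl chloride are inert to LiAlH4 at 0 °C and the neutral tartrate work-up spares the acetal.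

Step 7
Reactants: 8 3'-chloro-4-(1,3-dioxolan-2-yl)-2'-(hydroxymethyl)-6'-(propan-2-yloxy)-[1,1'-biphenyl]-2-ol
Product: 9 [3-chloro-4'-(1,3-dioxolan-2-yl)-2'-methoxy-6-(propan-2-yloxy)-[1,1'-biphenyl]-2-yl]methanol
Conditions: MeI, K2CO3, acetone, 45 °C
Reagents that add atoms: iodomethane, CI
Why: Williamson etherification is chemoselective because carbonate deprotonates the phenol but not the benzylic alcohol.

Step 8
Reactants: 9 [3-chloro-4'-(1,3-dioxolan-2-yl)-2'-methoxy-6-(propan-2-yloxy)-[1,1'-biphenyl]-2-yl]methanol
Product: 10 2-[2'-(bromomethyl)-3'-chloro-2-methoxy-6'-(propan-2-yloxy)-[1,1'-biphenyl]-4-yl]-1,3-dioxolane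
Conditions: CBr4, PPh3, CH2Cl2, 0 °C
Reagents that add atoms: carbon tetrabromide, BrC(Br)(Br)Br
Why: Appel bromination converts the primary benzylic alcohol into the bromide through an alkoxyphosphonium ion under essentially neutral conditions tolerated by the dioxolane.

Step 9
Reactants: 10 2-[2'-(bromomethyl)-3'-chloro-2-methoxy-6'-(propan-2-yloxy)-[1,1'-biphenyl]-4-yl]-1,3-dioxolane
Product: 11 {[3-chloro-4'-(1,3-dioxolan-2-yl)-2'-methoxy-6-(propan-2-yloxy)-[1,1'-biphenyl]-2-yl]methyl}triphenylphosphonium bromide
Conditions: PPh3, toluene, 100 °C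
Reagents that add atoms: triphenylphosphine, c1ccc(cc1)P(c1ccccc1)c1ccccc1
Why: SN2 quaternisation of PPh3 by the benzylic bromide gives the Wittig salt, which should crystallise from the hot non-polar solvent.

Step 10
Reactants: 12 3-bromo-5-chloro-4-hydroxybenzaldehyde
Product: 13 3-bromo-5-chloro-4-(propan-2-yloxy)benzaldehyde
Conditions: 2-bromopropane, K2CO3, KI (cat.), DMF, 80 °C
Reagents that add atoms: 2-bromopropane, CC(C)Br
Why: Williamson etherification of the acidic phenol flanked by two halogens is slow but feasible with a secondary bromide in DMF when iodide catalysis and heat are used.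

Step 11
Reactants: 13 3-bromo-5-chloro-4-(propan-2-yloxy)benzaldehyde
Product: 14 2-[3-bromo-5-chloro-4-(propan-2-yloxy)phenyl]-1,3-dioxolane
Conditions: ethylene glycol, p-TsOH (cat.), toluene, reflux, Dean–Stark
Reagents that add atoms: ethylene glycol, OCCO
Why: Acid-catalysed acetalisation with azeotropic water removal protects the ring D aldehyde so that only the ring C aldehyde is free in step 15.

Step 12
Reactants: 15 3-bromo-4-hydroxybenzaldehyde
Product: 16 3-bromo-4-(propan-2-yloxy)benzaldehyde
Conditions: 2-bromopropane, K2CO3, DMF, 70 °C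
Reagents that add atoms: 2-bromopropane, CC(C)Br
Why: Williamson etherification of the phenoxide with the secondary bromide in a dipolar aprotic solvent gives the ring C isopropyl ether.

Step 13
Reactants: 16 3-bromo-4-(propan-2-yloxy)benzaldehyde
Product: 17 4-(propan-2-yloxy)-3-(4,4,5,5-tetramethyl-1,3,2-dioxaborolan-2-yl)benzaldehyde
Conditions: B2pin2, Pd(dppf)Cl2 (cat.), KOAc, 1,4-dioxane, 90 °C
Reagents that add atoms: bis(pinacolato)diboron, CC1(C)OB(OC1(C)C)B1OC(C)(C)C(C)(C)O1
Why: Miyaura borylation (palladium-catalysed coupling of the aryl bromide with the diboron reagent, acetate as base) tolerates the aldehyde and gives the boronate needed for the ring C–ring D bond.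

Step 14
Reactants: 17 4-(propan-2-yloxy)-3-(4,4,5,5-tetramethyl-1,3,2-dioxaborolan-2-yl)benzaldehyde; 14 2-[3-bromo-5-chloro-4-(propan-2-yloxy)phenyl]-1,3-dioxolane
Product: 18 3'-chloro-5'-(1,3-dioxolan-2-yl)-2',6-bis(propan-2-yloxy)-[1,1'-biphenyl]-3-carbaldehyde
Conditions: Pd(PPh3)4 (cat.), K2CO3, DME/H2O, 85 °C
Reagents that add atoms: none
Why: Suzuki–Miyaura coupling forms the ring C–ring D bond with only two ortho substituents at the new axis, the Pd(PPh3)4 catalyst inserting into C–Br and not into C–Cl and the basic medium leaving acetal and aldehyde intact.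

Step 15
Reactants: 11 {[3-chloro-4'-(1,3-dioxolan-2-yl)-2'-methoxy-6-(propan-2-yloxy)-[1,1'-biphenyl]-2-yl]methyl}triphenylphosphonium bromide; 18 3'-chloro-5'-(1,3-dioxolan-2-yl)-2',6-bis(propan-2-yloxy)-[1,1'-biphenyl]-3-carbaldehyde
Product: 20 open-chain stilbene bis-dioxolane (E/Z mixture), via phosphorus ylide 19 (not isolated)
Conditions: KOtBu, THF, 0 °C; then 18, 0 °C to rt
Reagents that add atoms: none
Why: Wittig olefination of the unhindered aryl aldehyde with the semi-stabilised benzylic ylide joins b6 to ring C through a C=C bond whose E/Z ratio is irrelevant because the alkene is saturated in step 16.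

Step 16
Reactants: 20 open-chain stilbene bis-dioxolane (E/Z mixture)
Product: 21 open-chain bibenzyl bis-dioxolane
Conditions: TsNHNH2 (excess), NaOAc, DME/H2O, reflux
Reagents that add atoms: none
Why: Diimide reduction, a concerted syn transfer of two hydrogens from HN=NH generated from the sulfonyl hydrazide, saturates the stilbene without the hydrodechlorination that palladium-catalysed hydrogenation would risk.

Step 17
Reactants: 21 open-chain bibenzyl bis-dioxolane
Product: 22 open-chain bibenzyl dialdehyde
Conditions: 2 M HCl, THF, rt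
Reagents that add atoms: water, O
Why: Acid-catalysed acetal hydrolysis frees both aldehydes at once, while the aryl methyl ether, the aryl isopropyl ethers and the aryl chlorides are stable to dilute aqueous acid.

Step 18
Reactants: 22 open-chain bibenzyl dialdehyde
Product: 23 16-membered macrocyclic cis-stilbene tris(isopropyl ether)
Conditions: TiCl4, Zn, pyridine, THF, reflux, slow addition (high dilution)
Reagents that add atoms: none
Why: Intramolecular McMurry coupling (reductive carbonyl coupling by low-valent titanium to a titanium pinacolate followed by deoxygenation) under high dilution closes the 16-membered ring, tolerates aryl chlorides and is expected to favour the cis alkene imposed by the ring, although either geometry serves in step 19 because light interconverts them.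

Step 19
Reactants: 23 16-membered macrocyclic cis-stilbene tris(isopropyl ether)
Product: 25 phenanthrene-bridged macrocycle tris(isopropyl ether), via trans-dihydrophenanthrene 24 (not isolated)
Conditions: hν (medium-pressure Hg lamp, Pyrex), I2, propylene oxide, toluene, rt, about 1 mM, argon
Reagents that add atoms: none
Why: Mallory oxidative photocyclisation, in which the cis-stilbene closes by a photochemical conrotatory 6π electrocyclisation to the trans-dihydrophenanthrene that iodine aromatises while propylene oxide traps HI, should join the ring A carbon para to the methoxy group to the ring D carbon lying between the vinyl carbon and ring C, because the seven-atom tether through rings C and B can only span phenanthrene C4 and C6 and closure ortho to the methoxy group would crowd OMe and ring C into the same bay.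

Step 20
Reactants: 25 phenanthrene-bridged macrocycle tris(isopropyl ether)
Product: 26 target CNP0310669.0
Conditions: BCl3, CH2Cl2, −78 to 0 °C; then MeOH/H2O
Reagents that add atoms: none
Why: Lewis-acid ether cleavage with BCl3 removes the three secondary isopropyl groups, whose ionisation-type C–O scission is much faster than SN2-type demethylation, so the C7 methyl ether is retained.

Compound list
1 | 4-bromo-3-hydroxybenzaldehyde | O=Cc1ccc(Br)c(O)c1 | starting material
2 | 2-bromo-5-(1,3-dioxolan-2-yl)phenol | Oc1cc(ccc1Br)C1OCCO1 | intermediate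
3 | 2-chloro-5-hydroxybenzoic acid | OC(=O)c1cc(O)ccc1Cl | starting material
4 | propan-2-yl 2-chloro-5-(propan-2-yloxy)benzoate | CC(C)OC(=O)c1cc(OC(C)C)ccc1Cl | intermediate
5 | 2-chloro-5-(propan-2-yloxy)benzoic acid | OC(=O)c1cc(OC(C)C)ccc1Cl | intermediate
6 | 2-bromo-5-(1,3-dioxolan-2-yl)phenyl 2-chloro-5-(propan-2-yloxy)benzoate | Brc1ccc(cc1OC(=O)c1cc(OC(C)C)ccc1Cl)C1OCCO1 | intermediate
7 | 7-chloro-3-(1,3-dioxolan-2-yl)-10-(propan-2-yloxy)-6H-benzo[c]chromen-6-one | O=C1Oc2cc(C3OCCO3)ccc2-c2c(OC(C)C)ccc(Cl)c21 | intermediate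
8 | 3'-chloro-4-(1,3-dioxolan-2-yl)-2'-(hydroxymethyl)-6'-(propan-2-yloxy)-[1,1'-biphenyl]-2-ol | OCc1c(Cl)ccc(OC(C)C)c1-c1ccc(C2OCCO2)cc1O | intermediate
9 | [3-chloro-4'-(1,3-dioxolan-2-yl)-2'-methoxy-6-(propan-2-yloxy)-[1,1'-biphenyl]-2-yl]methanol | OCc1c(Cl)ccc(OC(C)C)c1-c1ccc(C2OCCO2)cc1OC | intermediate
10 | 2-[2'-(bromomethyl)-3'-chloro-2-methoxy-6'-(propan-2-yloxy)-[1,1'-biphenyl]-4-yl]-1,3-dioxolane | BrCc1c(Cl)ccc(OC(C)C)c1-c1ccc(C2OCCO2)cc1OC | intermediate
11 | {[3-chloro-4'-(1,3-dioxolan-2-yl)-2'-methoxy-6-(propan-2-yloxy)-[1,1'-biphenyl]-2-yl]methyl}triphenylphosphonium bromide | [Br-].COc1cc(C2OCCO2)ccc1-c1c(OC(C)C)ccc(Cl)c1C[P+](c1ccccc1)(c1ccccc1)c1ccccc1 | intermediate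
12 | 3-bromo-5-chloro-4-hydroxybenzaldehyde | O=Cc1cc(Cl)c(O)c(Br)c1 | starting material
13 | 3-bromo-5-chloro-4-(propan-2-yloxy)benzaldehyde | O=Cc1cc(Cl)c(OC(C)C)c(Br)c1 | intermediate
14 | 2-[3-bromo-5-chloro-4-(propan-2-yloxy)phenyl]-1,3-dioxolane | CC(C)Oc1c(Cl)cc(cc1Br)C1OCCO1 | intermediate
15 | 3-bromo-4-hydroxybenzaldehyde | O=Cc1ccc(O)c(Br)c1 | starting material
16 | 3-bromo-4-(propan-2-yloxy)benzaldehyde | O=Cc1ccc(OC(C)C)c(Br)c1 | intermediate
17 | 4-(propan-2-yloxy)-3-(4,4,5,5-tetramethyl-1,3,2-dioxaborolan-2-yl)benzaldehyde | O=Cc1ccc(OC(C)C)c(c1)B1OC(C)(C)C(C)(C)O1 | intermediate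
18 | 3'-chloro-5'-(1,3-dioxolan-2-yl)-2',6-bis(propan-2-yloxy)-[1,1'-biphenyl]-3-carbaldehyde | O=Cc1ccc(OC(C)C)c(c1)-c1cc(cc(Cl)c1OC(C)C)C1OCCO1 | intermediate
19 | phosphorus ylide of 11: {[3-chloro-4'-(1,3-dioxolan-2-yl)-2'-methoxy-6-(propan-2-yloxy)-[1,1'-biphenyl]-2-yl]methylidene}triphenylphosphorane | COc1cc(C2OCCO2)ccc1-c1c(OC(C)C)ccc(Cl)c1C=P(c1ccccc1)(c1ccccc1)c1ccccc1 | intermediate (not isolated)
20 | open-chain stilbene bis-dioxolane: 1,2-diarylethene joining b6 of the ring A–ring B biaryl of 9 to the former formyl carbon of 18, both dioxolanes retained, E/Z mixture | COc1cc(C2OCCO2)ccc1-c1c(OC(C)C)ccc(Cl)c1C=Cc1ccc(OC(C)C)c(c1)-c1cc(cc(Cl)c1OC(C)C)C1OCCO1 | intermediate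
21 | open-chain bibenzyl bis-dioxolane: the 1,2-diarylethane obtained by saturating the C=C of 20 | COc1cc(C2OCCO2)ccc1-c1c(OC(C)C)ccc(Cl)c1CCc1ccc(OC(C)C)c(c1)-c1cc(cc(Cl)c1OC(C)C)C1OCCO1 | intermediate
22 | open-chain bibenzyl dialdehyde: 3'-chloro-2'-{2-[3'-chloro-5'-formyl-2',6-bis(propan-2-yloxy)-[1,1'-biphenyl]-3-yl]ethyl}-2-methoxy-6'-(propan-2-yloxy)-[1,1'-biphenyl]-4-carbaldehyde | COc1cc(C=O)ccc1-c1c(OC(C)C)ccc(Cl)c1CCc1ccc(OC(C)C)c(c1)-c1cc(C=O)cc(Cl)c1OC(C)C | intermediate
23 | 16-membered macrocyclic cis-stilbene tris(isopropyl ether): the two formyl carbons of 22 joined as a (Z)-CH=CH bridge between ring A and ring D | CC(C)Oc1ccc(Cl)c(CCc3ccc(OC(C)C)c(c3)-c3cc(cc(Cl)c3OC(C)C)/C=C\c3ccc2c(OC)c3)c1-2 | intermediate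
24 | trans-4a,4b-dihydrophenanthrene from 23 (racemic, one enantiomer drawn): new bond between the ring A carbon para to OMe and the ring D carbon between the vinyl carbon and ring C, the two new CH hydrogens trans | COC1=CC2=CC=C3C=C(Cl)C(OC(C)C)=C4[C@@H]3[C@H]2C=C1c1c(OC(C)C)ccc(Cl)c1CCc1ccc(OC(C)C)c4c1 | intermediate (not isolated)
25 | phenanthrene-bridged macrocycle tris(isopropyl ether): the target with its three phenols (phenanthrene C3, ring B b2, ring C) as isopropyl ethers | COc1cc2ccc3cc(Cl)c(OC(C)C)c4c3c2cc1-c1c(OC(C)C)ccc(Cl)c1CCc1ccc(OC(C)C)c-4c1 | intermediate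
26 | target CNP0310669.0: 2-chloro-7-methoxyphenanthren-3-ol carrying at C6 the 3-chloro-6-hydroxyphenyl ring B and at C4 the 2-hydroxyphenyl ring C, rings B and C joined by a CH2CH2 bridge in a 12-membered ring | COc1cc2ccc3cc(Cl)c(O)c4c3c2cc1-c1c(O)ccc(Cl)c1CCc1ccc(O)c-4c1 | target

Total step count: 20 steps.
Longest linear sequence: 14 steps (from 3 through steps 2–9 and 15–20).

Steps most likely to fail (in route order)

Step 5. C–H cleavage at b1, a carbon flanked by the ester carbonyl and the isopropoxy group, may be slow. Hydrodebromination of ring A, base-mediated cleavage of the aryl ester, or insertion of palladium into the activated C–Cl bond could then take over. The fallback drops C–H activation and couples two carbon–halogen bonds. It sets out from acid 5 and phenol 2.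
- Carboxylate-directed ortho-lithiation of 5 (sec-butyllithium/TMEDA, THF, −78 °C) can only occur at b1, which the isopropoxy group activates further; an iodine quench should give 6-chloro-2-iodo-3-(propan-2-yloxy)benzoic acid F1.
- Oxalyl chloride with catalytic DMF would give the acid chloride F2, which acylates phenol 2 (Et3N, DMAP, CH2Cl2) to the bromo-iodo ester F3.
- Intramolecular reductive biaryl coupling under Stille–Kelly conditions (Pd(PPh3)4, Me3SnSnMe3, 1,4-dioxane, 100 °C) stannylates the C–I bond and couples it with the C–Br bond across the same ester tether.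

This returns to the route at lactone 7.

Step 18. Intermolecular carbonyl coupling to oligomers, or arrest at the pinacol stage, may compete with the closure of the 16-membered ring. The fallback replaces reductive carbonyl coupling by olefin metathesis and sets out from dialdehyde 22.
- Twofold Wittig methylenation (methyltriphenylphosphonium bromide, KOtBu, THF) should give the bis-styrene F4.
- Ring-closing metathesis with the second-generation Grubbs catalyst RuCl2(=CHPh)(PCy3)(H2IMes) in dilute toluene at 80 °C releases ethene and forms the stilbene bridge.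

This returns to the route at macrocycle 23, where either alkene geometry is acceptable.

Step 19. Within the strained ring the excited stilbene may not reach the closing geometry. The dihydrophenanthrene may revert faster than iodine oxidises it, closure may occur at the other ortho carbon of ring A, or a C–Cl bond may be photolysed. The fallback replaces the photochemical electrocyclisation by a ground-state palladium-catalysed ring closure from a bromide placed on ring A. It sets out from alcohol 9.
- NBS in MeCN at 0 °C should brominate ring A para to the methoxy group, its most electron-rich free position, giving the bromo alcohol F5.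
- The operations of steps 8, 9, 15, 16, 17 and 18 are then repeated on this series. They lead through the benzylic bromide F6, the phosphonium bromide F7, its ylide F8 (not isolated), the open-chain bromo stilbene F9 (from the ylide and aldehyde 18), the bromo bibenzyl F10 and the bromo dialdehyde F11 to the macrocyclic bromo cis-stilbene F12.
- Intramolecular direct arylation of F12 (Pd(OAc)2, PPh3, K2CO3, pivalic acid, DMA, 120 °C) forms the C4a–C4b bond between the brominated ring A carbon and the inner C–H of ring D, the same chemistry as step 5.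

This returns to the route at phenanthrene 25.

Further compounds
F1 | step 5 | 6-chloro-2-iodo-3-(propan-2-yloxy)benzoic acid | OC(=O)c1c(I)c(OC(C)C)ccc1Cl
F2 | step 5 | 6-chloro-2-iodo-3-(propan-2-yloxy)benzoyl chloride | ClC(=O)c1c(I)c(OC(C)C)ccc1Cl
F3 | step 5 | 2-bromo-5-(1,3-dioxolan-2-yl)phenyl 6-chloro-2-iodo-3-(propan-2-yloxy)benzoate | Brc1ccc(cc1OC(=O)c1c(I)c(OC(C)C)ccc1Cl)C1OCCO1
F4 | step 18 | bis-styrene: 22 with both formyl groups replaced by vinyl groups | COc1cc(C=C)ccc1-c1c(OC(C)C)ccc(Cl)c1CCc1ccc(OC(C)C)c(c1)-c1cc(C=C)cc(Cl)c1OC(C)C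
F5 | step 19 | [5'-bromo-3-chloro-4'-(1,3-dioxolan-2-yl)-2'-methoxy-6-(propan-2-yloxy)-[1,1'-biphenyl]-2-yl]methanol | OCc1c(Cl)ccc(OC(C)C)c1-c1cc(Br)c(C2OCCO2)cc1OC
F6 | step 19 | 2-[5-bromo-2'-(bromomethyl)-3'-chloro-2-methoxy-6'-(propan-2-yloxy)-[1,1'-biphenyl]-4-yl]-1,3-dioxolane | BrCc1c(Cl)ccc(OC(C)C)c1-c1cc(Br)c(C2OCCO2)cc1OC
F7 | step 19 | {[5'-bromo-3-chloro-4'-(1,3-dioxolan-2-yl)-2'-methoxy-6-(propan-2-yloxy)-[1,1'-biphenyl]-2-yl]methyl}triphenylphosphonium bromide | [Br-].COc1cc(C2OCCO2)c(Br)cc1-c1c(OC(C)C)ccc(Cl)c1C[P+](c1ccccc1)(c1ccccc1)c1ccccc1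
F8 | step 19 | phosphorus ylide of F7 | COc1cc(C2OCCO2)c(Br)cc1-c1c(OC(C)C)ccc(Cl)c1C=P(c1ccccc1)(c1ccccc1)c1ccccc1
F9 | step 19 | bromo analogue of 20 (Br on ring A para to OMe, E/Z mixture) | COc1cc(C2OCCO2)c(Br)cc1-c1c(OC(C)C)ccc(Cl)c1C=Cc1ccc(OC(C)C)c(c1)-c1cc(cc(Cl)c1OC(C)C)C1OCCO1
F10 | step 19 | bromo analogue of 21 | COc1cc(C2OCCO2)c(Br)cc1-c1c(OC(C)C)ccc(Cl)c1CCc1ccc(OC(C)C)c(c1)-c1cc(cc(Cl)c1OC(C)C)C1OCCO1
F11 | step 19 | bromo analogue of 22 (Br ortho to the ring A formyl group) | COc1cc(C=O)c(Br)cc1-c1c(OC(C)C)ccc(Cl)c1CCc1ccc(OC(C)C)c(c1)-c1cc(C=O)cc(Cl)c1OC(C)C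
F12 | step 19 | bromo analogue of 23 (Z; Br on the ring A carbon ortho to the stilbene carbon and para to OMe) | CC(C)Oc1ccc(Cl)c(CCc3ccc(OC(C)C)c(c3)-c3cc(cc(Cl)c3OC(C)C)/C=C\c3c(Br)cc2c(OC)c3)c1-2
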